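Ring B (the cyclobutane C4–C5–C11–C10) is cut at C10–C11. This bond joins the α-carbons of the C1 enone and of the C9 carbinol, so a 1,4-dicarbonyl lies hidden across it. Oxidation of a bis-enol ether with (NH4)2Ce(NO3)6 forms that bond, closes ring B, sets C10 and C11 and returns both carbonyls. The precursor is the cis-fused ring A/ring C bicycle bearing a C9=C10 enol ether and a C1=C11 dienol ether. Its two enol oxygens point apart (O9 is trans to C4 across C9=C10, an estimated 6 Å from O1), so no O–Si–O bridge can join them; two separate triethylsilyl enol ethers, each made regiospecifically, are used.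

Key step: step 13

Locants (all bicyclic and tricyclic compounds): ring A = C1(=O)–C2=C3(CH3)–C4–C5–C11; ring C = C4–C10(CH3)–C9–C8–C7(O)–C6(CH3)2–C5; ring B = cyclobutane C4–C5–C11–C10, formed in step 13.

Assumption (step 1): the iridium catalyst carrying (R)-SEGPHOS is taken to add the prenyl group to the Si face of aldehyde 3, which gives the 4R alcohol 4; if the sense is the reverse, (S)-SEGPHOS is used.

Step 1
Reactants: 1 hex-5-en-1-ol; 2 3-methylbuta-1,2-diene
Product: 4 (4R)-3,3-dimethylnona-1,8-dien-4-ol, via hex-5-enal 3 (not isolated)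
Conditions: [Ir(cod)Cl]2 (2.5 mol%), (R)-SEGPHOS (5 mol%), 4-cyano-3-nitrobenzoic acid (10 mol%), allyl acetate (10 mol%), Cs2CO3 (20 mol%), threefold excess of the allene, toluene, 70 °C, sealed tube
Reagents that add atoms: none
Why: Iridium-catalysed transfer-hydrogenative carbonyl reverse prenylation: the alcohol is dehydrogenated to 3, the iridium hydride adds to the allene, and the prenyl iridium species adds through its tertiary carbon in a closed chair transition state whose aldehyde face is fixed by the chiral ligand, which sets the carbinol centre (the later C7) with no atom lost.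

Step 2
Reactants: 4 (4R)-3,3-dimethylnona-1,8-dien-4-ol
Product: 5 (4R)-4-(tert-butyldimethylsilyloxy)-3,3-dimethylnona-1,8-diene
Conditions: tBuMe2SiOTf, 2,6-lutidine, CH2Cl2, −78 → 0 °C
Reagents that add atoms: tert-butyldimethylsilyl trifluoromethanesulfonate, CC(C)(C)[Si](C)(C)OS(=O)(=O)C(F)(F)F
Why: Silylation of the hindered neopentylic alcohol with the silyl triflate, which touches no stereocentre.

Step 3
Reactants: 5 (4R)-4-(tert-butyldimethylsilyloxy)-3,3-dimethylnona-1,8-diene
Product: 6 (1R)-1-(tert-butyldimethylsilyloxy)-2,2-dimethylcyclohept-3-ene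
Conditions: second-generation Grubbs catalyst (3 mol%), CH2Cl2 (0.01 M), 40 °C
Reagents that add atoms: none
Why: Ring-closing metathesis of the 1,8-diene to the cycloheptene, helped by the gem-dimethyl group and driven by loss of ethene.

Step 4
Reactants: 6 (1R)-1-(tert-butyldimethylsilyloxy)-2,2-dimethylcyclohept-3-ene
Product: 7 (5R)-5-(tert-butyldimethylsilyloxy)-4,4-dimethylcyclohept-2-en-1-one
Conditions: Rh2(cap)4 (dirhodium tetracaprolactamate, 1 mol%), tBuOOH (70% aq, 5 equiv), ClCH2CH2Cl, 40 °C
Reagents that add atoms: tert-butyl hydroperoxide, CC(C)(C)OO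
Why: Radical allylic oxidation: the alkene has only one allylic CH2 (the other allylic carbon is quaternary) and the peroxyl radical is taken up at the unhindered allyl terminus, which should give the 4,4-dimethyl enone.

Step 5
Reactants: 8 (E)-pent-3-en-2-one
Product: 9 (E)-2-(tert-butyldimethylsilyloxy)penta-1,3-diene
Conditions: tBuMe2SiOTf, Et3N, Et2O, 0 °C
Reagents that add atoms: tert-butyldimethylsilyl trifluoromethanesulfonate, CC(C)(C)[Si](C)(C)OS(=O)(=O)C(F)(F)F
Why: Soft enolisation of the methyl ketone on its methyl side gives the 2-silyloxy diene and leaves the E alkene intact.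

Step 6
Reactants: 7 (5R)-5-(tert-butyldimethylsilyloxy)-4,4-dimethylcyclohept-2-en-1-one; 9 (E)-2-(tert-butyldimethylsilyloxy)penta-1,3-diene
Product: 10 cis-fused Diels–Alder adduct (C10 ketone; C1=C2 tert-butyldimethylsilyl enol ether; C3 methyl cis to C10; C7 tert-butyldimethylsilyl ether; H4/H5/O7 on one face of ring C; 7R)
Conditions: AlBr3/AlMe3 (5:1; 0.2 equiv AlBr3), twofold excess of the diene, toluene–CH2Cl2, −20 → 0 °C; Et3N quench
Reagents that add atoms: none
Why: Lewis acid-catalysed Diels–Alder reaction in which every atom of both partners ends up in the adduct: the unsubstituted diene terminus C11 (para to the silyloxy group) bonds to the hindered β-carbon C5 and the methyl-bearing terminus C3 to C4 (ortho rule), suprafacial addition to the ring alkene gives the cis C4–C5 fusion, and the diene should approach the face of the ring alkene opposite the C7 silyloxy group, the usual sense for a cycloalkenone substituted on its saturated flank, which sets C4 and C5 from C7 (the endo centre C3 is removed in step 8).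

Step 7
Reactants: 10 cis-fused Diels–Alder adduct
Product: 11 C10-methylene silyl enol ether (exocyclic C10=CH2; C1=C2 tert-butyldimethylsilyl enol ether; C3 methyl; C7 tert-butyldimethylsilyl ether)
Conditions: Cp2TiMe2 (3 equiv), toluene, 70 °C, dark
Reagents that add atoms: bis(cyclopentadienyl)dimethyltitanium, [CH3-].[CH3-].[Ti+4].c1cc[cH-]c1.c1cc[cH-]c1
Why: Petasis methylenation: the non-basic titanium methylidene converts the C10 ketone into the exocyclic alkene without epimerising the adjacent C4 and leaves the silyl enol ether and the silyl ether alone.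

Step 8
Reactants: 11 C10-methylene silyl enol ether
Product: 12 C10-methylene enone (C1 ketone; C2=C3 with methyl on C3; exocyclic C10=CH2; C7 tert-butyldimethylsilyl ether)
Conditions: Pd(OAc)2 (1.1 equiv), MeCN, 25 °C
Reagents that add atoms: none
Why: Saegusa–Ito oxidation: the palladium enolate formed at C2 loses the hydrogen on C3, which places the alkene at C2=C3 and removes the stereocentre at C3.

Step 9
Reactants: 12 C10-methylene enone
Product: 13 C9-hydroxy C10-methylene enone (both C9 epimers)
Conditions: SeO2 (0.3 equiv), tBuOOH (5.5 M in decane, 2.5 equiv), CH2Cl2, 0 → 25 °C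
Reagents that add atoms: tert-butyl hydroperoxide, CC(C)(C)OO (its oxygen is passed on by selenium dioxide, O=[Se]=O)
Why: Selenium dioxide allylic hydroxylation (ene reaction then [2,3] shift) of the electron-rich exocyclic alkene at the ring CH2 C9, which is preferred over the CH at C4 as in β-pinene-type alkenes, while the electron-poor enone alkene does not react.

Step 10
Reactants: 13 C9-hydroxy C10-methylene enone
Product: 14 C9-keto C10-methylene enone (α-methylene ketone; ring A enone unchanged)
Conditions: Dess–Martin periodinane, CH2Cl2, 0 °C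
Reagents that add atoms: none
Why: Dess–Martin oxidation of the secondary allylic alcohol, which removes the transient C9 centre.

Step 11
Reactants: 14 C9-keto C10-methylene enone
Product: 15 C9=C10 triethylsilyl enol ether enone (C10 methyl; ring A enone; C7 tert-butyldimethylsilyl ether)
Conditions: RhCl(PPh3)3 (2 mol%), Et3SiH (1.2 equiv), THF, 50 °C
Reagents that add atoms: triethylsilane, CC[SiH](CC)CC
Why: Rhodium-catalysed 1,4-hydrosilylation of an enone: the s-cis exo-methylene enone takes up Si–H across oxygen and the terminal CH2 faster than the s-trans, β,β-disubstituted ring A enone, which places the enol ether double bond at C9=C10 and nowhere else.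

Step 12
Reactants: 15 C9=C10 triethylsilyl enol ether enone
Product: 17 bis(triethylsilyl) enol ether of the cis-fused diketone (C9=C10 and C1=C11 enol ethers; C2=C3; C7 tert-butyldimethylsilyl ether), via lithium dienolate 16 (not isolated)
Conditions: LiN(iPr)2 (1.3 equiv), THF, −78 °C; Et3SiCl, −78 → −40 °C; cold NaHCO3 work-up
Reagents that add atoms: chlorotriethylsilane, CC[Si](Cl)(CC)CC
Why: Kinetic α′-deprotonation of the cyclohexenone at C11 and O-silylation give the cross-conjugated dienol ether; the C9 carbonyl is already masked, so neither C8 enolisation nor loss of the C7 silyloxy group can occur.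

Step 13
Reactants: 17 bis(triethylsilyl) enol ether of the cis-fused diketone
Product: 18 tricyclic diketone silyl ether (ring B closed; C1 enone; C9 ketone; C7 tert-butyldimethylsilyl ether)
Conditions: (NH4)2Ce(NO3)6 (2.2 equiv), NaHCO3 (6 equiv), MeCN (0.01 M), −30 → 0 °C
Reagents that add atoms: none
Why: Proposed new method: tetravalent cerium removes one electron from an enol ether (expected first at the tetrasubstituted C9=C10 unit; oxidation of the dienol ether first leads to the same bond), the radical cation is captured at C10 by C11 of the other enol ether, and a second oxidation with loss of both triethylsilyl groups leaves the C9 ketone and the C1 enone, which makes the closure irreversible and pays for the ring strain. The closest known reactions are the cerium-mediated cross-coupling of two silyl enol ethers, free or silicon-tethered, to unsymmetrical 1,4-diketones and the oxidative cyclisation of 1,6-diester dienolates to cyclobutane-1,2-diesters. Ring B closes in a 4-exo-trig mode (C11=C1 lies outside the new ring). C11 is controlled by the cis C4–C5 fusion, since C10 hangs from C4 on one face of ring A and can reach C11 only there, and C10 is controlled by ring C, which holds C9 on the side of C6 so that the methyl group must point towards the enone bridge. The step needs C–C coupling to beat capture of the oxidised enol ether by nitrate or water and intermolecular coupling; the substrate secures this because the bulky C6 takes the pseudo-equatorial place on C5 and so puts C10 pseudo-axial on C4, an estimated 3 Å from C11, while high dilution and the bicarbonate buffer suppress the other paths. Regiochemistry (C10 rather than C8, C11 rather than C4) was fixed in steps 11 and 12.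

Step 14
Reactants: 18 tricyclic diketone silyl ether
Product: 19 tricyclic hydroxy diketone (free C7 alcohol; β-hydroxy ketone)
Conditions: HF (48% aq), MeCN, 0 → 25 °C
Reagents that add atoms: none
Why: Acidic fluoride cleaves the hindered silyl ether without the base that would trigger retro-aldol cleavage or β-elimination of the β-hydroxy ketone.

Step 15
Reactants: 19 tricyclic hydroxy diketone; 20 3-methylbutanal
Product: 22 C7 isovalerate C9 alcohol (O7 and O9 trans on ring C), via samarium-bound hemiacetal 21 (not isolated)
Conditions: SmI2 (30 mol%, premixed with the aldehyde), sixfold excess of the aldehyde, THF, −10 °C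
Reagents that add atoms: none
Why: Evans–Tishchenko reduction, an addition of one aldehyde molecule with no atom lost: the hemiacetal formed at O7 delivers its hydride to the C9 ketone within a six-membered samarium chelate on the face of O7, which gives the 1,3-anti C9 alcohol and leaves the isovalerate on O7, and premixing lets the aldehyde consume the divalent samarium before the diketone is added.

Step 16
Reactants: 22 C7 isovalerate C9 alcohol; 23 (E)-2-methylbut-2-enoyl chloride
Product: 24 CNP0194415.1
Conditions: Et3N, DMAP, CH2Cl2, 0 → 40 °C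
Reagents that add atoms: none
Why: DMAP-catalysed acylation of the remaining hindered C9 alcohol with the acid chloride, which changes neither the configuration at C9 nor the E alkene geometry.

Compound list
1 | hex-5-en-1-ol | C=CCCCCO | starting material
2 | 3-methylbuta-1,2-diene | CC(C)=C=C | starting material
3 | hex-5-enal (formed from 1 in the flask) | C=CCCCC=O | intermediate (not isolated)
4 | (4R)-3,3-dimethylnona-1,8-dien-4-ol | C=CC(C)(C)[C@H](O)CCCC=C | intermediate
5 | (4R)-4-(tert-butyldimethylsilyloxy)-3,3-dimethylnona-1,8-diene | C=CC(C)(C)[C@H](O[Si](C)(C)C(C)(C)C)CCCC=C | intermediate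
6 | (1R)-1-(tert-butyldimethylsilyloxy)-2,2-dimethylcyclohept-3-ene | CC1(C)C=CCCC[C@H]1O[Si](C)(C)C(C)(C)C | intermediate
7 | (5R)-5-(tert-butyldimethylsilyloxy)-4,4-dimethylcyclohept-2-en-1-one | O=C1C=CC(C)(C)[C@H](O[Si](C)(C)C(C)(C)C)CC1 | intermediate
8 | (E)-pent-3-en-2-one | C/C=C/C(C)=O | starting material
9 | (E)-2-(tert-butyldimethylsilyloxy)penta-1,3-diene | C/C=C/C(=C)O[Si](C)(C)C(C)(C)C | intermediate
10 | cis-fused Diels–Alder adduct: C10 ketone; C1=C2 tert-butyldimethylsilyl enol ether; C3 methyl cis to C10; C7 tert-butyldimethylsilyl ether; H4, H5 and O7 on one face of ring C; 7R | O=C1CC[C@@H](O[Si](C)(C)C(C)(C)C)C(C)(C)[C@@H]2CC(O[Si](C)(C)C(C)(C)C)=C[C@H](C)[C@H]12 | intermediate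
11 | C10-methylene silyl enol ether: exocyclic C10=CH2; C1=C2 tert-butyldimethylsilyl enol ether; C3 methyl cis to C10; C7 tert-butyldimethylsilyl ether | C=C1CC[C@@H](O[Si](C)(C)C(C)(C)C)C(C)(C)[C@@H]2CC(O[Si](C)(C)C(C)(C)C)=C[C@H](C)[C@H]12 | intermediate
12 | C10-methylene enone: cis-fused; C1 ketone; C2=C3 with methyl on C3; exocyclic C10=CH2; C7 tert-butyldimethylsilyl ether | C=C1CC[C@@H](O[Si](C)(C)C(C)(C)C)C(C)(C)[C@@H]2CC(=O)C=C(C)[C@H]12 | intermediate
13 | C9-hydroxy C10-methylene enone: C9 allylic alcohol (both C9 epimers); ring A enone; C7 tert-butyldimethylsilyl ether | C=C1C(O)C[C@@H](O[Si](C)(C)C(C)(C)C)C(C)(C)[C@@H]2CC(=O)C=C(C)[C@H]12 | intermediate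
14 | C9-keto C10-methylene enone: C9 ketone with exocyclic C10=CH2; ring A enone; C7 tert-butyldimethylsilyl ether | C=C1C(=O)C[C@@H](O[Si](C)(C)C(C)(C)C)C(C)(C)[C@@H]2CC(=O)C=C(C)[C@H]12 | intermediate
15 | C9=C10 triethylsilyl enol ether enone: C10 methyl; ring A enone; C7 tert-butyldimethylsilyl ether | CC1=C(O[Si](CC)(CC)CC)C[C@@H](O[Si](C)(C)C(C)(C)C)C(C)(C)[C@@H]2CC(=O)C=C(C)[C@H]12 | intermediate
16 | lithium C1=C11 dienolate of the C9=C10 triethylsilyl enol ether enone | CC1=C(O[Si](CC)(CC)CC)C[C@@H](O[Si](C)(C)C(C)(C)C)C(C)(C)[C@@H]2C=C([O-])C=C(C)[C@H]12.[Li+] | intermediate (not isolated)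
17 | bis(triethylsilyl) enol ether of the cis-fused diketone: C9=C10 and C1=C11 enol ethers; C2=C3; C7 tert-butyldimethylsilyl ether | CC1=C(O[Si](CC)(CC)CC)C[C@@H](O[Si](C)(C)C(C)(C)C)C(C)(C)[C@@H]2C=C(O[Si](CC)(CC)CC)C=C(C)[C@H]12 | intermediate (precursor of the key step)
18 | tricyclic diketone silyl ether: ring B closed; C1 enone; C9 ketone; C7 tert-butyldimethylsilyl ether | O=C1C[C@@H](O[Si](C)(C)C(C)(C)C)C(C)(C)[C@@H]2[C@H]3C(=O)C=C(C)[C@@H]2[C@]31C | intermediate (product of the key step)
19 | tricyclic hydroxy diketone: free C7 alcohol; C1 enone; C9 ketone | O=C1C[C@@H](O)C(C)(C)[C@@H]2[C@H]3C(=O)C=C(C)[C@@H]2[C@]31C | intermediate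
20 | 3-methylbutanal | CC(C)CC=O | starting material
21 | O7 hemiacetal of the tricyclic hydroxy diketone with 3-methylbutanal (samarium-bound in the flask; drawn as the free hemiacetal) | O=C1C[C@@H](OC(O)CC(C)C)C(C)(C)[C@@H]2[C@H]3C(=O)C=C(C)[C@@H]2[C@]31C | intermediate (not isolated)
22 | C7 isovalerate C9 alcohol; O7 and O9 trans on ring C | O[C@@H]1C[C@@H](OC(=O)CC(C)C)C(C)(C)[C@@H]2[C@H]3C(=O)C=C(C)[C@@H]2[C@]31C | intermediate
23 | (E)-2-methylbut-2-enoyl chloride | C/C=C(\C)C(=O)Cl | starting material
24 | CNP0194415.1: C7 isovalerate C9 tiglate; 4R,5S,7R,9R,10R,11R in the locants used here | C/C=C(\C)C(=O)O[C@@H]1C[C@@H](OC(=O)CC(C)C)C(C)(C)[C@@H]2[C@H]3C(=O)C=C(C)[C@@H]2[C@]31C | target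

Total step count: 16. Longest linear sequence: 15 (steps 1–4 and 6–16, from hex-5-en-1-ol).

Steps most likely to fail

Step 13 (bears the label). What may go wrong: after the first oxidation, capture of the C10 radical cation by nitrate or water, or simple hydrolysis of the enol ethers, outruns the strained four-membered ring closure. Fallback by known chemistry, setting out from 15: LiN(iPr)2 in THF at −78 °C followed by N-bromosuccinimide should brominate the kinetic C11 enolate on the face away from the pseudo-axial C10 and give the 11-bromo enone F1. Tetrabutylammonium difluorotriphenylsilicate in THF at −20 °C then cleaves the triethylsilyl enol ether, and the C9 enolate so freed displaces bromide from C11 with inversion (intramolecular ketone enolate alkylation, 4-exo-tet, a known way to bicyclo[3.1.1]heptanones). O-alkylation is excluded because O9 is trans to C4. The fallback comes back to the route at 18.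

Step 6. What may go wrong: the Lewis acid destroys the silyloxy diene or strips the C7 silyl ether before the slow cycloaddition at the neopentylic C5, or facial discrimination by the remote C7 group is eroded. Fallback, setting out from 7: a Lewis acid-free thermal cycloaddition with the doubly activated diene (E)-4-methoxy-2-(trimethylsilyloxy)penta-1,3-diene F2, made from commercial (E)-4-methoxypent-3-en-2-one with LiN(iPr)2 and Me3SiCl. In toluene at 140 °C (sealed tube) it should give the methoxy adduct F3. Cp2TiMe2 converts its C10 ketone into the methylene compound F4, and dilute HCl in THF hydrolyses the enol ether and eliminates methanol. The fallback comes back to the route at 12.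

Step 9. What may go wrong: hydrogen abstraction at the doubly allylic C4–H instead of C9–H2, or over-oxidation. Fallback, setting out from 10, puts the oxygen on C9 before the methylene group is made. KN(SiMe3)2 in THF at −78 °C followed by 2-(phenylsulfonyl)-3-phenyloxaziridine hydroxylates the kinetic C9 enolate to the 9-hydroxy ketone F5. Et3SiCl and imidazole give the silyl ether F6, Cp2TiMe2 gives the methylene compound F7, and Pd(OAc)2 gives the enone F8. AcOH/THF/H2O then removes the triethylsilyl group. The fallback comes back to the route at 13.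

Further compounds
F1 | step 13 | 11-bromo derivative of 15 (Br on C11 trans to C10) | CC1=C(O[Si](CC)(CC)CC)C[C@@H](O[Si](C)(C)C(C)(C)C)C(C)(C)[C@@H]2[C@@H](Br)C(=O)C=C(C)[C@H]12
F2 | step 6 | (E)-4-methoxy-2-(trimethylsilyloxy)penta-1,3-diene | CO/C(C)=C/C(=C)O[Si](C)(C)C
F3 | step 6 | cis-fused adduct: C10 ketone; C1=C2 trimethylsilyl enol ether; C3 methoxy and methyl (either C3 epimer); C7 tert-butyldimethylsilyl ether | O=C1CC[C@@H](O[Si](C)(C)C(C)(C)C)C(C)(C)[C@@H]2CC(O[Si](C)(C)C)=CC(C)(OC)[C@H]12
F4 | step 6 | C10-methylene analogue of F3 | C=C1CC[C@@H](O[Si](C)(C)C(C)(C)C)C(C)(C)[C@@H]2CC(O[Si](C)(C)C)=CC(C)(OC)[C@H]12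
F5 | step 9 | 9-hydroxy derivative of 10 (either C9 epimer) | O=C1C(O)C[C@@H](O[Si](C)(C)C(C)(C)C)C(C)(C)[C@@H]2CC(O[Si](C)(C)C(C)(C)C)=C[C@H](C)[C@H]12
F6 | step 9 | 9-triethylsilyl ether of F5 | O=C1C(O[Si](CC)(CC)CC)C[C@@H](O[Si](C)(C)C(C)(C)C)C(C)(C)[C@@H]2CC(O[Si](C)(C)C(C)(C)C)=C[C@H](C)[C@H]12
F7 | step 9 | C10-methylene analogue of F6 | C=C1C(O[Si](CC)(CC)CC)C[C@@H](O[Si](C)(C)C(C)(C)C)C(C)(C)[C@@H]2CC(O[Si](C)(C)C(C)(C)C)=C[C@H](C)[C@H]12
F8 | step 9 | 9-triethylsilyl ether of 13 (ring A enone) | C=C1C(O[Si](CC)(CC)CC)C[C@@H](O[Si](C)(C)C(C)(C)C)C(C)(C)[C@@H]2CC(=O)C=C(C)[C@H]12
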